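Drimane numbering: C10 is the methyl-bearing quaternary fusion carbon, C5 the fusion CH, C6 the ring CH2, C7 the olefinic CH, C8 its methyl-bearing partner, C9 the CH carrying the chain. The key step exploits that ring B is two three-carbon units, the allylic triad C6–C5–C10 of ring A (β-cyclogeranyl cation) and the isoprenoid triad C7–C8–C9 (senecioate dienolate), joined at C6–C7 and C9–C10. In one operation the cation is captured at C6 by C7, and the monocyclic enoate so formed closes ring B by protonation at C5 and attack of C9 on cationic C10. A menthyl ester allows separation of the enantiomeric series; a Grignard coupling adds the farnesyl chain.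

Key step: step 3

Remark: β-cyclogeraniol is taken as a purchased compound (it is otherwise one NaBH4 reduction from β-cyclocitral); menthol, senecioyl chloride and (2E,6E)-farnesyl bromide are the other starting materials.

Step 1
Reactants: 1 (−)-menthol, (1R,2S,5R)-5-methyl-2-(propan-2-yl)cyclohexan-1-ol; 2 3-methylbut-2-enoyl chloride
Product: 3 (1R,2S,5R)-menthyl 3-methylbut-2-enoate
Conditions: pyridine, DMAP (cat.), CH2Cl2, 0 → 20 °C
Reagents that add atoms: none
Why: DMAP-catalysed acylation of the secondary alcohol by the acid chloride leaves the three menthol stereocenters untouched, and any deconjugated 3-methylbut-3-enoate formed through the vinylketene gives the same dienolate in step 2.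

Step 2
Reactants: 3 (1R,2S,5R)-menthyl 3-methylbut-2-enoate
Product: 4 menthyl trimethylsilyl dienolate, trimethyl[(3-methyl-1-{[(1R,2S,5R)-5-methyl-2-(propan-2-yl)cyclohexyl]oxy}buta-1,3-dien-1-yl)oxy]silane
Conditions: LiN(i-Pr)2, THF, −78 °C; then Me3SiCl, −78 → 0 °C; used crude
Reagents that add atoms: chlorotrimethylsilane (Me3SiCl), C[Si](C)(C)Cl
Why: Kinetic γ-deprotonation of the senecioate gives the extended enolate, which is silylated on oxygen to the silyl ketene acetal (silyl dienolate formation), obtained as a mixture of ketene-acetal geometric isomers that does not matter for step 3.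

Step 3
Reactants: 4 menthyl trimethylsilyl dienolate; 5 β-cyclogeraniol, (2,6,6-trimethylcyclohex-1-en-1-yl)methanol
Product: 7 (1R,2S,5R)-menthyl (1S,4aS,8aS)-drim-7-en-11-oate, via menthyl (2E)-β-monocyclofarnesate 6 (not isolated)
Conditions: 4 (1.5 equiv), BF3·OEt2 (3 equiv, added last), CH2Cl2, −78 → 20 °C
Reagents that add atoms: none
Why: Proposed new method: BF3 ionises the allylic alcohol 5 to the β-cyclogeranyl cation, whose unhindered primary terminus C6 is captured by the terminal γ-carbon (C7) of silyl dienolate 4 in a vinylogous Mukaiyama-type SN1 alkylation, giving the (2E)-enoate 6 while silicon leaves as Me3SiF and the former hydroxyl group remains as the Brønsted acid HOBF2·BF3. That acid should protonate the tetrasubstituted C5=C10 alkene of 6 at C5, and the C10 cation is then attacked by C9 of the enoate in a 6-endo-trig cation–olefin closure of ring B through a chair transition state, the C8 cation finally losing the axial C7 proton to leave the C7=C8 alkene. The closest known reaction types are the Lewis-acid γ-alkylation of silyl dienolates by allylic cations and the acid-induced cyclization of farnesic and monocyclofarnesic esters to drim-7-en-11-oates; new is their union into one dehydrative [3+3] annulation in which the alcohol supplies the proton. The chair closure with C6 and C9 both equatorial on ring A sets C5 and C10 as the trans fusion, and the E geometry of the C8=C9 enoate places the ester equatorial at C9, so one relative configuration (5S*,9S*,10S*) is expected. The absolute sense is not induced: both ring enantiomers form, as diastereomers because of the menthyl group, and 7 is separated from its (1R,4aR,8aR) diastereomer (and from any C9 epimer derived from (2Z)-6) by chromatography or crystallization. The step needs γ over α attack of the dienolate, C6 over C10 capture of the cation and C7 over C9 deprotonation at the end, which rest on the terminal HOMO coefficient and bulk of 4, on the steric shielding of the tertiary terminus C10, and on the kinetic preference for loss of the axial ring proton at C7.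

Step 4
Reactants: 7 (1R,2S,5R)-menthyl (1S,4aS,8aS)-drim-7-en-11-oate
Product: 8 drimenol of the natural series, [(1S,4aS,8aS)-2,5,5,8a-tetramethyl-1,4,4a,5,6,7,8,8a-octahydronaphthalen-1-yl]methanol
Conditions: LiAlH4, THF, 0 → 65 °C
Reagents that add atoms: none
Why: Hydride reduction of the ester to the primary alcohol releases the auxiliary as menthol and affects neither the isolated trisubstituted alkene nor the three ring stereocenters.

Step 5
Reactants: 8 drimenol
Product: 9 drimenyl bromide, (1S,4aS,8aS)-1-(bromomethyl)-2,5,5,8a-tetramethyl-1,4,4a,5,6,7,8,8a-octahydronaphthalene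
Conditions: CBr4, PPh3, CH2Cl2, 0 → 20 °C
Reagents that add atoms: carbon tetrabromide, BrC(Br)(Br)Br
Why: The Appel reaction replaces the primary hydroxyl by bromide through an alkoxyphosphonium ion under neutral conditions, so the C9 stereocenter and the homoallylic alkene should stay intact.

Step 6
Reactants: 9 drimenyl bromide; 10 (2E,6E)-farnesyl bromide, (2E,6E)-1-bromo-3,7,11-trimethyldodeca-2,6,10-triene
Product: 12 target, (1S,4aS,8aS)-2,5,5,8a-tetramethyl-1-[(3E,7E)-4,8,12-trimethyltrideca-3,7,11-trien-1-yl]-1,4,4a,5,6,7,8,8a-octahydronaphthalene, via drimenylmagnesium bromide 11 (not isolated)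
Conditions: Mg, THF, 45 °C; then 10, Li2CuCl4 (5 mol %), THF, −78 → 0 °C
Reagents that add atoms: magnesium, [Mg] (retained only in intermediate 11)
Why: Magnesium insertion gives the primary Grignard reagent 11, and its copper-catalysed cross-coupling with the allylic bromide 10 should join C11 (the CH2 on C9) to the primary carbon of the farnesyl unit with retention of both E alkenes, attack at the tertiary allylic terminus being disfavoured and no stereocenter being touched.

Compound list
1 | (−)-menthol, (1R,2S,5R)-5-methyl-2-(propan-2-yl)cyclohexan-1-ol | C[C@@H]1CC[C@H]([C@@H](C1)O)C(C)C | starting material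
2 | 3-methylbut-2-enoyl chloride (senecioyl chloride) | CC(C)=CC(Cl)=O | starting material
3 | (1R,2S,5R)-menthyl 3-methylbut-2-enoate | C[C@@H]1CC[C@H]([C@@H](C1)OC(=O)C=C(C)C)C(C)C | intermediate
4 | trimethyl[(3-methyl-1-{[(1R,2S,5R)-5-methyl-2-(propan-2-yl)cyclohexyl]oxy}buta-1,3-dien-1-yl)oxy]silane (silyl dienolate, ketene-acetal geometry not defined) | C[C@@H]1CC[C@H]([C@@H](C1)OC(O[Si](C)(C)C)=CC(C)=C)C(C)C | intermediate
5 | β-cyclogeraniol, (2,6,6-trimethylcyclohex-1-en-1-yl)methanol | OCC1=C(C)CCCC1(C)C | starting material
6 | (1R,2S,5R)-menthyl (2E)-3-methyl-5-(2,6,6-trimethylcyclohex-1-en-1-yl)pent-2-enoate (menthyl β-monocyclofarnesate; formed in the flask, not isolated) | C[C@@H]1CC[C@H]([C@@H](C1)OC(=O)/C=C(\C)CCC2=C(C)CCCC2(C)C)C(C)C | intermediate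
7 | (1R,2S,5R)-menthyl (1S,4aS,8aS)-2,5,5,8a-tetramethyl-1,4,4a,5,6,7,8,8a-octahydronaphthalene-1-carboxylate (menthyl drim-7-en-11-oate; trans-fused, ester equatorial) | C[C@@H]1CC[C@H]([C@@H](C1)OC(=O)[C@H]2C(C)=CC[C@H]3C(C)(C)CCC[C@]23C)C(C)C | intermediate
8 | drimenol, [(1S,4aS,8aS)-2,5,5,8a-tetramethyl-1,4,4a,5,6,7,8,8a-octahydronaphthalen-1-yl]methanol | OC[C@H]1C(C)=CC[C@H]2C(C)(C)CCC[C@]12C | intermediate
9 | drimenyl bromide, (1S,4aS,8aS)-1-(bromomethyl)-2,5,5,8a-tetramethyl-1,4,4a,5,6,7,8,8a-octahydronaphthalene | BrC[C@H]1C(C)=CC[C@H]2C(C)(C)CCC[C@]12C | intermediate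
10 | (2E,6E)-farnesyl bromide, (2E,6E)-1-bromo-3,7,11-trimethyldodeca-2,6,10-triene | CC(C)=CCC/C(C)=C/CC/C(C)=C/CBr | starting material
11 | bromo{[(1S,4aS,8aS)-2,5,5,8a-tetramethyl-1,4,4a,5,6,7,8,8a-octahydronaphthalen-1-yl]methyl}magnesium (drimenylmagnesium bromide; formed in the flask, not isolated) | Br[Mg]C[C@H]1C(C)=CC[C@H]2C(C)(C)CCC[C@]12C | intermediate
12 | (1S,4aS,8aS)-2,5,5,8a-tetramethyl-1-[(3E,7E)-4,8,12-trimethyltrideca-3,7,11-trien-1-yl]-1,4,4a,5,6,7,8,8a-octahydronaphthalene (CNP0141177.1) | CC(C)=CCC/C(C)=C/CC/C(C)=C/CC[C@H]1C(C)=CC[C@H]2C(C)(C)CCC[C@]12C | target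

Total step count: 6. Longest linear sequence: 6 steps (1 and 2 → 3 → 4 → 7 → 8 → 9 → 12).

Steps most likely to fail

Step 3 (proposed new method). The cascade may stop after the first bond if the hydroxyl proton is used up by silyl transfer from 4 to 5, so that too little Brønsted acid remains for the ring closure. The allyl cation may also be lost to elimination and oligomerisation before it is captured. The fallback uses known reactions in separate operations and sets out from 5. PBr3 (pyridine cat., Et2O, −10 °C) gives 2-(bromomethyl)-1,3,3-trimethylcyclohex-1-ene F1. ZnBr2-catalysed γ-alkylation of silyl dienolate 4 with F1 in CH2Cl2 gives 6, which is now isolated. Proton-initiated cyclization of 6 with FSO3H in 2-nitropropane at −78 °C, followed by the same diastereomer separation, comes back to the route at 7.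

Step 6. Magnesium insertion at the β-branched bromide may be incomplete, either partner may homocouple, and some attack at the tertiary allylic terminus may occur. The resulting hydrocarbons are isomeric with 12 and hard to remove. The fallback sets out from 9 and reverses the order of events through a sulfone. Displacement with PhSO2Na (n-Bu4NI, DMF, 80 °C) gives (1S,4aS,8aS)-1-[(benzenesulfonyl)methyl]-2,5,5,8a-tetramethyl-1,4,4a,5,6,7,8,8a-octahydronaphthalene F2. Deprotonation with n-BuLi (THF, −78 °C) and alkylation with 10 gives the farnesylated sulfone F3, a polar mixture of epimers at the sulfonyl carbon that can be purified on silica. Reductive desulfonylation with Na/Hg (Na2HPO4, MeOH, −20 °C) comes back to the route at 12.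

Step 5. Displacement of the oxyphosphonium group at the β-branched primary carbon may be slow, letting elimination or homoallyl–cyclopropylcarbinyl rearrangement compete. The fallback sets out from 8 and separates activation from substitution. Tf2O and pyridine (CH2Cl2, −78 °C) give [(1S,4aS,8aS)-2,5,5,8a-tetramethyl-1,4,4a,5,6,7,8,8a-octahydronaphthalen-1-yl]methyl trifluoromethanesulfonate F4. This is used at once with LiBr (THF, 0 → 20 °C) and comes back to the route at 9.

Further compounds
F1 | step 3 | 2-(bromomethyl)-1,3,3-trimethylcyclohex-1-ene (β-cyclogeranyl bromide) | BrCC1=C(C)CCCC1(C)C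
F2 | step 6 | (1S,4aS,8aS)-1-[(benzenesulfonyl)methyl]-2,5,5,8a-tetramethyl-1,4,4a,5,6,7,8,8a-octahydronaphthalene | O=S(=O)(C[C@H]1C(C)=CC[C@H]2C(C)(C)CCC[C@]12C)c1ccccc1
F3 | step 6 | (1S,4aS,8aS)-1-[(3E,7E)-1-(benzenesulfonyl)-4,8,12-trimethyltrideca-3,7,11-trien-1-yl]-2,5,5,8a-tetramethyl-1,4,4a,5,6,7,8,8a-octahydronaphthalene (both epimers at the sulfonyl carbon) | CC(C)=CCC/C(C)=C/CC/C(C)=C/CC([C@H]1C(C)=CC[C@H]2C(C)(C)CCC[C@]12C)S(=O)(=O)c1ccccc1
F4 | step 5 | [(1S,4aS,8aS)-2,5,5,8a-tetramethyl-1,4,4a,5,6,7,8,8a-octahydronaphthalen-1-yl]methyl trifluoromethanesulfonate | O=S(=O)(OC[C@H]1C(C)=CC[C@H]2C(C)(C)CCC[C@]12C)C(F)(F)F
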